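**Conventions.** Pterocarpan numbering is used throughout: ring A (C1–C4, C4a, C11b), ring B (O5, C6, C6a, C11a), ring C (O11), ring D (C6b–C10a), and ring E, the 2,2-dimethyl-3,4-dihydro-2H-pyran fused on C1 (its oxygen) and C2 (its CH2). "Ring-E pterocarpan" means this pentacyclic skeleton with the 9-methoxy group.

## The problem

The target is a pterocarpan: a chroman (rings A and B) cis-fused through C6a–C11a to a 2,3-dihydrobenzofuran (rings C and D). Ring D carries a methoxy group at C9, and ring A carries the fused dimethylpyran ring E next to a free C3 phenol. There are two stereocentres, C6a and C11a, both S. A six/five fusion of this kind exists only cis, so C11a follows from C6a once rings B and C are both closed. The real stereochemical task is therefore the absolute configuration of C6a, a tertiary benzylic CH with no heteroatom to serve as a handle. The C11a–O11 bond is a benzylic ether on a 2,4,6-trioxygenated ring: acid ionises it (and loss of H6a then erases the stereocentre) and hydrogenation cleaves it, so the end game must avoid both, and the C3 phenol should stay masked until the last step. Ring A has three oxygen atoms with three different roles (ring E ether at C1, phenol at C3, ring B ether at C4a), and they must be told apart starting from a symmetrical 1,3,5-trioxygenated benzene. The feature that opens a short route is that C11a is at the aldehyde oxidation level on ring A ortho to O5, while C6a–C6 is a two-carbon alkene unit on ring D ortho to O11. A ring A salicylaldehyde and a ring D ortho-oxygenated styrene thus contain every skeletal atom. A plain styrene would bond to C11a through its terminal carbon C6 and give a bridged skeleton; a sulfur substituent on C6 is needed to make C6a the nucleophilic carbon.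

## Retrosynthesis

**End game.** Target 14 is traced to its silyl ether 13 (O3–Si bond) and 13 to the 6-phenylthio compound 12 (C6–H exchanged for C6–S).
- The bulky silyl group keeps the C3 oxygen out of every cationic event and is removed by fluoride, which leaves the C11a–O11 bond alone.
- Sulfur at C6 is the element that makes the next cut possible, and a C–S bond next to oxygen can be cut homolytically under neutral conditions.
- The neighbouring choice, an oxygen substituent at C6, would need ionic reduction under acid, which ring C would not survive.
- The forward steps are asked only to leave C6a and C11a untouched.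

**Key disconnection.** 12 is cut at three bonds, C6a–C11a, C6–O5 and O11–C11a, giving aldehyde 6 (rings A and E, aldehyde carbon = C11a) and vinyl sulfide 10 (ring D with C6a=C6). The ring B-closed chroman 11 lies between them.
- Cutting only one of the two C–O bonds would leave C6a to be set in a separate asymmetric operation; this cut creates C6a in the same event that joins the halves.
- Both precursors are stereocentre-free and each is a short elaboration of a commercial benzaldehyde.
- The forward reaction must deliver four things: bonding through C6a and not C6; capture of the C6 thionium ion by O5 and not O11; facial control at C6a by a chiral counteranion; and a medium free of protic acid.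
- The silyl groups are chosen for these demands: a small trimethylsilyl group on O5 (fast thionium capture) and a tert-butyldimethylsilyl group on O11 (slow to attack early, still able to leave as a silylium ion in the last closure).

**Ring A/E fragment.** 6 is the trimethylsilyl ether of salicylaldehyde 5. In 5 the ring E C–O bond is cut to give the ortho-prenyl phenol 4, the prenyl C–C bond is cut to give 2 and prenyl bromide 3, and the O4–Si bond of 2 is cut to give 1.
- Silylating the para hydroxyl first leaves two equivalent ortho hydroxyls and two equivalent ring positions, so C-prenylation and cyclisation can give only one chroman, the one with the ring oxygen next to the formyl group.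
- Cyclising the unprotected prenyl compound would leave open which hydroxyl closes the ring.
- The forward steps need mono-silylation at the most acidic hydroxyl, C-alkylation rather than O-alkylation, and an acid mild enough for the aryl silyl ether.

**Ring D fragment.** 10 is cut at the C6a=C6 double bond into aldehyde 8 and phosphonate 9 (Horner–Wadsworth–Emmons), and 8 is the silyl ether of 7.
- The tert-butyldimethylsilyl group is put on before the olefination because it survives the phosphonate anion and chromatography; a trimethylsilyl ether would not.
- The forward reaction must give the E alkene, so that one defined geometry enters the key step.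

## Roads not taken

**Alternative 1:** The cut is C6a–C11a alone, made by intramolecular C–H insertion.
- Forward key step: diazo ester A1 (a ring D aryldiazoacetate whose ortho oxygen carries the ring A benzyl group, C11a being its CH2) is decomposed by Rh2(PTTL)4 (PTTL = N-phthaloyl-tert-leucinate; a divalent rhodium carboxylate dimer), used as whichever enantiomer leads to the configuration of the target. The carbenoid carbon C6a inserts into the C11a–H bond and closes ring C, giving the cis-2-aryl-2,3-dihydrobenzofuran-3-carboxylate A2, whose ester carbon is the future C6.
- Merits: this insertion is an established, highly enantioselective way to cis-2-aryl-dihydrobenzofuran-3-carboxylates, and it sets both stereocentres in one catalytic step.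
- Weak points for this target:
  - The insertion site is flanked by a fully substituted 2,6-dioxygenated aryl ring, and the electron-rich ring and the ether oxygen offer the carbenoid other outlets.
  - A1 requires a 2,4,6-trioxygenated benzylic electrophile, a class that ionises readily.
  - Ring B is still open after the key step, so ester reduction, selective unmasking of O5, Mitsunobu closure and final deprotection remain.
  - A2 has an epimerisable α-aryl ester centre at C6a.
- Comparison: in precedent for the key step this road is clearly stronger than the chosen one. The chosen plan sets against it that rings B and C close together from two stereocentre-free pieces, that about four steps are saved, and that no epimerisable intermediate is passed.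

**Alternative 2:** The cut is the aryl–carbon bond C11a–C11b; ring B is closed last by Friedel–Crafts reaction.
- Forward key step: BF3·OEt2 ionises the 2-acetoxy-2,3-dihydrobenzofuran A3 to the cyclic oxocarbenium ion at C11a, and ring A attacks through C11b to give A4, which is identical with 13.
- Merits: the cis fusion is automatic, the bond uses the innate nucleophilicity of ring A, and the product needs only desilylation, with no auxiliary atom to remove.
- Weak points:
  - C6a is not addressed by the key step and must be installed beforehand in a separate asymmetric sequence, at a position α to an acetal carbon.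
  - The oxocarbenium ion has H6a next to it, and loss of that proton would aromatise ring C and delete the stereocentre for good.
  - Ring A can attack through C4 as well as C11b, so the regiochemistry rests on the bulk of the O3 silyl group.
- Comparison: the end game is one step shorter and tin-free, which is better than the chosen plan. The chosen plan sets against it that its key step itself creates C6a and that its cationic intermediates are trapped intramolecularly before a proton can be lost.

**Alternative 3:** The cuts are C6a–C6b and O11–C11a; ring D comes from a quinone.
- Forward key step: 2-methoxy-1,4-benzoquinone A6 is activated by a TADDOL-derived titanium complex (from TiCl4, Ti(OiPr)4 and the chiral diol; tetravalent titanium). C6a of chromene A5 (rings A, B and E) attacks it, and the quinone oxygen closes on the C11a cation, giving the 8-hydroxy pterocarpan A7.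
- Merits: convergent; a formal [3+2] reaction of this type is known for chromenes and alkoxyquinones; ring C and both stereocentres arise in one step; A5 is one step from 5.
- Weak points:
  - The chiral titanium complex is needed in stoichiometric amount and its selectivity depends on the substrate.
  - [2+2] adducts compete.
  - The surplus C8 hydroxyl costs two further steps (triflation, reduction).
- Comparison: in closeness to precedent this road is ahead of the chosen plan, and its length is similar. The chosen plan sets against it catalytic control of C6a and a product with no surplus oxygen. This road is kept as the retreat if step 7 fails.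

Key step: step 7

Assumption: 12 is formed and carried on as a mixture of C6 epimers, because C6 loses its substituent in step 8. The silyl group drawn on the C11a oxygen of 11 is the tert-butyldimethylsilyl group released in the preceding catalytic turnover; exchange for trimethylsilyl would change only which disiloxane is lost.

## Route

Step 1
Reactants: 1 2,4,6-trihydroxybenzaldehyde
Product: 2 2,6-dihydroxy-4-(triisopropylsilyloxy)benzaldehyde
Conditions: TIPSCl (1.0 equiv), imidazole, DMF, −20 → 0 °C
Reagents that add atoms: triisopropylsilyl chloride (TIPSCl), CC(C)[Si](Cl)(C(C)C)C(C)C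
Why: Phenol silylation; the para hydroxyl is the most acidic, lies outside the formyl chelate and is the least hindered, so a bulky silyl chloride used in deficiency at low temperature should select it, and the symmetry of 1 means only one 4-O-ether can form.

Step 2
Reactants: 2 2,6-dihydroxy-4-(triisopropylsilyloxy)benzaldehyde; 3 1-bromo-3-methylbut-2-ene
Product: 4 2,6-dihydroxy-3-(3-methylbut-2-en-1-yl)-4-(triisopropylsilyloxy)benzaldehyde
Conditions: DBU, THF, 0 °C → rt
Reagents that add atoms: none
Why: Base-mediated C-prenylation of an acylphloroglucinol-type phenoxide, whose ambident anion reacts at the ring carbon ortho and para to oxygen; the two open ring positions of 2 are equivalent, so one mono-C-prenyl isomer results, and the non-aqueous amidine base spares the silyl ether.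

Step 3
Reactants: 4 2,6-dihydroxy-3-(3-methylbut-2-en-1-yl)-4-(triisopropylsilyloxy)benzaldehyde
Product: 5 7-hydroxy-2,2-dimethyl-5-(triisopropylsilyloxy)chroman-8-carbaldehyde
Conditions: TsOH·H2O (10 mol%), toluene, 70 °C
Reagents that add atoms: none
Why: Acid-catalysed cyclisation of an ortho-prenyl phenol to a 2,2-dimethylchroman by Markovnikov protonation and capture of the tertiary cation; only one free hydroxyl is next to the prenyl group (the other neighbour is silylated), so the ring oxygen ends up ortho to the formyl group as ring E requires.

Step 4
Reactants: 5 7-hydroxy-2,2-dimethyl-5-(triisopropylsilyloxy)chroman-8-carbaldehyde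
Product: 6 2,2-dimethyl-5-(triisopropylsilyloxy)-7-(trimethylsilyloxy)chroman-8-carbaldehyde
Conditions: TMSCl, Et3N, CH2Cl2, 0 °C → rt; pentane, filtration, evaporation; used without chromatography
Reagents that add atoms: trimethylsilyl chloride (TMSCl), C[Si](C)(C)Cl
Why: Standard silylation of a chelated phenol; trimethylsilyl is chosen because it is the silyl group most easily handed on from oxygen in step 7, and the moisture-sensitive ether is used directly.

Step 5
Reactants: 7 2-hydroxy-4-methoxybenzaldehyde
Product: 8 2-(tert-butyldimethylsilyloxy)-4-methoxybenzaldehyde
Conditions: TBSCl, imidazole, DMF, rt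
Reagents that add atoms: tert-butyldimethylsilyl chloride (TBSCl), CC(C)(C)[Si](C)(C)Cl
Why: Standard phenol silylation; the tert-butyldimethylsilyl ether is robust enough for the olefination and for chromatography.

Step 6
Reactants: 8 2-(tert-butyldimethylsilyloxy)-4-methoxybenzaldehyde; 9 diethyl (phenylthiomethyl)phosphonate
Product: 10 tert-butyl{5-methoxy-2-[(E)-2-(phenylthio)ethenyl]phenoxy}dimethylsilane
Conditions: 9, n-BuLi, THF, −78 °C; then 8, −78 °C → rt
Reagents that add atoms: none
Why: Horner–Wadsworth–Emmons olefination with a sulfur-stabilised phosphonate carbanion, which with aryl aldehydes should favour the E vinyl sulfide; any Z isomer should be separable by chromatography.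

Step 7
Reactants: 6 2,2-dimethyl-5-(triisopropylsilyloxy)-7-(trimethylsilyloxy)chroman-8-carbaldehyde; 10 tert-butyl{5-methoxy-2-[(E)-2-(phenylthio)ethenyl]phenoxy}dimethylsilane
Product: 12 (6aR,11aS)-6-(phenylthio)-3-O-triisopropylsilyl ring-E pterocarpan (both C6 epimers), via ring-B-closed 2-phenylthio-4-silyloxychroman 11 (not isolated)
Conditions: imidodiphosphorimidate acid HN[P(=NSO2CF3)(O2Ar*)]2 (Ar* = (S)-3,3'-diaryl-1,1'-binaphthyl-2,2'-diyl, or the mirror image as the sense of induction requires; 5 mol%), pre-silylated with allylSiMe3 (volatiles removed); 10 (1.2 equiv), toluene, 4 Å MS, −60 → −20 °C; Et3N quench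
Reagents that add atoms: none
Why: Proposed new method: the silylated imidodiphosphorimidate is a silylium Lewis acid that turns aldehyde 6 into a silyloxocarbenium ion paired with the chiral anion; vinyl sulfide 10 attacks it through C6a, the carbon beta to sulfur, forming C6a–C11a and a thionium ion at C6, which the neighbouring O5 trimethylsilyl ether captures at once in a 6-exo-trig closure (ring B) that releases Me3Si+ and gives 11. The C11a silyloxy group of 11, benzylic to the 2,4,6-trioxygenated ring A, is then ionised by the silylium ion and leaves as the disiloxane, and the ring D oxygen O11 closes ring C by 5-exo-trig attack on the benzylic cation, releasing tBuMe2Si+ to carry the cycle on. The closest known reaction types are Lewis acid-promoted Prins- and Mukaiyama-type additions of vinyl sulfides to aldehydes and acetals, acid-catalysed inverse-demand [4+2] reactions of ortho-quinone methides made from salicylaldehydes, and silylium imidodiphosphorimidate catalysis of additions to aldehydes; the combination of C–C bond formation, thionium capture and benzylic substitution on these two partners is new. C6a is set in the C–C bond-forming step by the chiral anion, which must discriminate the faces of the vinyl sulfide within the ion pair; C11a is set in the last closure by the substrate, because O11 is tethered to the aryl group on C6a and can reach only the cis face of the cation, so the configuration first formed at C11a does not matter; C6 arises as either epimer and is removed in step 8. The first bond must form at C6a and not C6: the sulfur lone pair stabilises the C6 cation directly as a thionium ion, whereas the competing C6a benzylic cation needs ring D coplanar with it, which the ortho silyloxy group opposes. The thionium ion must be captured by O5 and not O11: the small, labile trimethylsilyl group on O5 against the bulky tert-butyldimethylsilyl group on O11, together with a [4+2]-like geometry of the first step that places C6 over O5, should secure this. The aprotic silylium medium supplies no proton, so 10 is not protonated at C6a and cannot cyclise on itself.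

Step 8
Reactants: 12 (6aR,11aS)-6-(phenylthio)-3-O-triisopropylsilyl ring-E pterocarpan
Product: 13 (6aS,11aS)-3-O-triisopropylsilyl ring-E pterocarpan
Conditions: Bu3SnH, AIBN, toluene, 110 °C
Reagents that add atoms: none
Why: Radical-chain reduction of an α-alkoxy phenyl sulfide; the tin radical abstracts the phenylthio group, the oxygen-stabilised C6 radical takes hydrogen from Bu3SnH, and the neutral conditions leave the C11a–O11 bond and both stereocentres untouched (the C6a descriptor changes from R to S only because C6 loses sulfur).

Step 9
Reactants: 13 (6aS,11aS)-3-O-triisopropylsilyl ring-E pterocarpan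
Product: 14 (6aS,11aS)-9-methoxy ring-E pterocarpan-3-ol (target CNP0207547.1)
Conditions: Bu4NF, AcOH, THF, 0 °C
Reagents that add atoms: none
Why: Fluoride cleavage of an aryl silyl ether; buffering with acetic acid keeps the liberated electron-rich phenol protonated, and no acid strong enough to ionise C11a–O11 is present.

## Compound list

1 | 2,4,6-trihydroxybenzaldehyde | O=Cc1c(O)cc(O)cc1O | starting material
2 | 2,6-dihydroxy-4-(triisopropylsilyloxy)benzaldehyde | O=Cc1c(O)cc(O[Si](C(C)C)(C(C)C)C(C)C)cc1O | intermediate
3 | 1-bromo-3-methylbut-2-ene (prenyl bromide) | CC(C)=CCBr | starting material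
4 | 2,6-dihydroxy-3-(3-methylbut-2-en-1-yl)-4-(triisopropylsilyloxy)benzaldehyde | O=Cc1c(O)cc(O[Si](C(C)C)(C(C)C)C(C)C)c(CC=C(C)C)c1O | intermediate
5 | 7-hydroxy-2,2-dimethyl-5-(triisopropylsilyloxy)chroman-8-carbaldehyde | O=Cc1c(O)cc(O[Si](C(C)C)(C(C)C)C(C)C)c2CCC(C)(C)Oc12 | intermediate
6 | 2,2-dimethyl-5-(triisopropylsilyloxy)-7-(trimethylsilyloxy)chroman-8-carbaldehyde | O=Cc1c(O[Si](C)(C)C)cc(O[Si](C(C)C)(C(C)C)C(C)C)c2CCC(C)(C)Oc12 | intermediate
7 | 2-hydroxy-4-methoxybenzaldehyde | COc1ccc(C=O)c(O)c1 | starting material
8 | 2-(tert-butyldimethylsilyloxy)-4-methoxybenzaldehyde | COc1ccc(C=O)c(O[Si](C)(C)C(C)(C)C)c1 | intermediate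
9 | diethyl (phenylthiomethyl)phosphonate | CCOP(=O)(CSc1ccccc1)OCC | starting material
10 | tert-butyl{5-methoxy-2-[(E)-2-(phenylthio)ethenyl]phenoxy}dimethylsilane | COc1ccc(/C=C/Sc2ccccc2)c(O[Si](C)(C)C(C)(C)C)c1 | intermediate
11 | (9R)-10-(tert-butyldimethylsilyloxy)-9-[2-(tert-butyldimethylsilyloxy)-4-methoxyphenyl]-2,2-dimethyl-8-(phenylthio)-5-(triisopropylsilyloxy)-3,4,9,10-tetrahydro-2H,8H-pyrano[2,3-f]chromene (rings A, B, E closed; O11–C11a not yet formed; C9 = C6a; either configuration at C8 = C6 and C10 = C11a) | COc1ccc([C@@H]2C(O[Si](C)(C)C(C)(C)C)c3c(cc(O[Si](C(C)C)(C(C)C)C(C)C)c4c3OC(C)(C)CC4)OC2Sc2ccccc2)c(O[Si](C)(C)C(C)(C)C)c1 | intermediate (not isolated)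
12 | (6aR,11aS)-9-methoxy-6-(phenylthio)-3-(triisopropylsilyloxy)pterocarpan with ring E fused at C1 (O) and C2 (CH2); both C6 epimers | COc1ccc2c(c1)O[C@@H]1c3c(cc(O[Si](C(C)C)(C(C)C)C(C)C)c4c3OC(C)(C)CC4)OC(Sc3ccccc3)[C@H]21 | intermediate
13 | (6aS,11aS)-9-methoxy-3-(triisopropylsilyloxy)pterocarpan with ring E fused at C1 (O) and C2 (CH2) | COc1ccc2c(c1)O[C@@H]1c3c(cc(O[Si](C(C)C)(C(C)C)C(C)C)c4c3OC(C)(C)CC4)OC[C@H]21 | intermediate
14 | (6aS,11aS)-9-methoxypterocarpan-3-ol with ring E (2,2-dimethyl-3,4-dihydro-2H-pyran) fused at C1 (O) and C2 (CH2) | COc1ccc2c(c1)O[C@@H]1c3c(cc(O)c4c3OC(C)(C)CC4)OC[C@H]21 | target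

## Step count and least certain steps

Total: 9 steps. Longest linear sequence: 7 steps (1, 2, 3, 4, 7, 8, 9); steps 5 and 6 form the second branch.

**Step 7 (key step).** Four processes could defeat it:
- bonding through C6 under styrene-type polarity, because ring D is itself a strong donor;
- capture of the thionium ion by the ring D oxygen, closing a five-membered O,S-acetal instead of ring B;
- loss of the C6a proton from the thionium ion or from the C11a cation, which would erase the stereocentre;
- weak facial discrimination by the anion on a very stabilised, hindered silyloxocarbenium ion.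

The fallback uses known chemistry and sets out from 5. An intramolecular Wittig reaction with vinyltriphenylphosphonium bromide (NaH, DMF, 70 °C) should give 2,2-dimethyl-5-(triisopropylsilyloxy)-3,4-dihydro-2H,8H-pyrano[2,3-f]chromene F1 (the same compound as A5). Its formal [3+2] reaction with 2-methoxy-1,4-benzoquinone (A6), promoted by the TADDOL-derived titanium complex from TiCl4, Ti(OiPr)4 and the chiral diol (tetravalent titanium; CH2Cl2, −78 °C), should give (6aS,11aS)-8-hydroxy-9-methoxy-3-O-triisopropylsilyl ring-E pterocarpan F2 (the same compound as A7). Triflation with PhNTf2 and Et3N should give the 8-trifluoromethanesulfonate of F2, F3. Reduction with Pd(OAc)2, PPh3, HCO2H and Et3N in DMF at 60 °C removes the triflate and returns to the route at 13.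

**Step 1.** Silylation may spread to an ortho hydroxyl or occur twice, because the ortho hydroxyls are only alternately chelated. The fallback decides the regiochemistry by chelation at a later stage. From 1, C-prenylation with 3 (DBU, THF) should give 2,4,6-trihydroxy-3-(3-methylbut-2-en-1-yl)benzaldehyde F4. Acid cyclisation (TsOH·H2O, toluene), with chromatographic separation from the isomeric chroman formed through the para hydroxyl, should give 5,7-dihydroxy-2,2-dimethylchroman-8-carbaldehyde F5. In F5 only the para hydroxyl is outside the chelate, so TIPSCl and imidazole should silylate it cleanly. The fallback comes back at 5.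

**Step 2.** O-alkylation or double alkylation may compete with mono-C-alkylation, and the reacting ring carbon is crowded by the neighbouring silyl ether. The fallback builds ring E by condensation and electrocyclisation instead of alkylation. From 2, 3-methylbut-2-enal with catalytic ethylenediammonium diacetate in refluxing toluene should give 7-hydroxy-2,2-dimethyl-5-(triisopropylsilyloxy)-2H-chromene-8-carbaldehyde F6 (Knoevenagel-type condensation, then oxa-electrocyclisation through the only free neighbouring oxygen). Hydrogenation of the chromene double bond (H2, Pd/C, EtOAc) comes back at 5.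

**Step 6.** Silyl transfer from the phenol oxygen to the alkoxide of the phosphonate adduct may stall the elimination, and the E selectivity may be incomplete. The fallback makes the alkene by addition to an alkyne. From 8, Colvin homologation (Me3SiCHN2, LiN(iPr)2, THF, −78 °C → rt) should give tert-butyl(2-ethynyl-5-methoxyphenoxy)dimethylsilane F7. Anti-Markovnikov syn hydrothiolation with PhSH catalysed by RhCl(PPh3)3 should then give the E vinyl sulfide and comes back at 10.

**Step 8.** Chain propagation may be slow because a phenylthio O,S-acetal is only a moderate radical precursor, and prolonged heating could degrade the benzylic ether. The fallback changes the mode of C–S cleavage from a homolytic chain to hydrogenolysis on nickel: nickel boride made from NiCl2·6H2O and NaBH4 in MeOH–THF at 0 °C, from 12 directly to 13. It makes no new compound (entry F0).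

## Further compounds

F1 | step 7 | 2,2-dimethyl-5-(triisopropylsilyloxy)-3,4-dihydro-2H,8H-pyrano[2,3-f]chromene | C1=Cc2c(cc(O[Si](C(C)C)(C(C)C)C(C)C)c3c2OC(C)(C)CC3)OC1
F2 | step 7 | (6aS,11aS)-8-hydroxy-9-methoxy-3-O-triisopropylsilyl ring-E pterocarpan | COc1c(O)cc2c(c1)O[C@@H]1c3c(cc(O[Si](C(C)C)(C(C)C)C(C)C)c4c3OC(C)(C)CC4)OC[C@H]21
F3 | step 7 | (6aS,11aS)-9-methoxy-3-O-triisopropylsilyl ring-E pterocarpan-8-yl trifluoromethanesulfonate | COc1c(OS(=O)(=O)C(F)(F)F)cc2c(c1)O[C@@H]1c3c(cc(O[Si](C(C)C)(C(C)C)C(C)C)c4c3OC(C)(C)CC4)OC[C@H]21
F4 | step 1 | 2,4,6-trihydroxy-3-(3-methylbut-2-en-1-yl)benzaldehyde | O=Cc1c(O)cc(O)c(CC=C(C)C)c1O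
F5 | step 1 | 5,7-dihydroxy-2,2-dimethylchroman-8-carbaldehyde | O=Cc1c(O)cc(O)c2CCC(C)(C)Oc12
F6 | step 2 | 7-hydroxy-2,2-dimethyl-5-(triisopropylsilyloxy)-2H-chromene-8-carbaldehyde | O=Cc1c(O)cc(O[Si](C(C)C)(C(C)C)C(C)C)c2C=CC(C)(C)Oc12
F7 | step 6 | tert-butyl(2-ethynyl-5-methoxyphenoxy)dimethylsilane | COc1ccc(C#C)c(O[Si](C)(C)C(C)(C)C)c1
F0 | step 8 | none | none
A1 | alternative 1 | ethyl 2-diazo-2-{2-[(5,7-bis(tert-butyldimethylsilyloxy)-2,2-dimethylchroman-8-yl)methoxy]-4-methoxyphenyl}acetate | COc1ccc(C(=[N+]=[N-])C(=O)OCC)c(c1)OCc1c(O[Si](C)(C)C(C)(C)C)cc(O[Si](C)(C)C(C)(C)C)c2c1OC(C)(C)CC2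
A2 | alternative 1 | ethyl cis-2-[5,7-bis(tert-butyldimethylsilyloxy)-2,2-dimethylchroman-8-yl]-6-methoxy-2,3-dihydrobenzofuran-3-carboxylate (C2 = C11a and C3 = C6a arranged as in the target) | COc1ccc2c(c1)O[C@H](c3c(O[Si](C)(C)C(C)(C)C)cc(O[Si](C)(C)C(C)(C)C)c4c3OC(C)(C)CC4)[C@@H]2C(=O)OCC
A3 | alternative 2 | 3-{[2,2-dimethyl-5-(triisopropylsilyloxy)chroman-7-yl]oxymethyl}-6-methoxy-2,3-dihydrobenzofuran-2-yl acetate (C3 = C6a arranged as in the target; either configuration at C2) | COc1ccc2c(c1)OC(OC(C)=O)[C@@H]2COc1cc(O[Si](C(C)C)(C(C)C)C(C)C)c2CCC(C)(C)Oc2c1
A4 | alternative 2 | (6aS,11aS)-3-O-triisopropylsilyl ring-E pterocarpan (identical with 13) | COc1ccc2c(c1)O[C@@H]1c3c(cc(O[Si](C(C)C)(C(C)C)C(C)C)c4c3OC(C)(C)CC4)OC[C@H]21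
A5 | alternative 3 | 2,2-dimethyl-5-(triisopropylsilyloxy)-3,4-dihydro-2H,8H-pyrano[2,3-f]chromene | C1=Cc2c(cc(O[Si](C(C)C)(C(C)C)C(C)C)c3c2OC(C)(C)CC3)OC1
A6 | alternative 3 | 2-methoxy-1,4-benzoquinone | COC1=CC(=O)C=CC1=O
A7 | alternative 3 | (6aS,11aS)-8-hydroxy-9-methoxy-3-O-triisopropylsilyl ring-E pterocarpan | COc1c(O)cc2c(c1)O[C@@H]1c3c(cc(O[Si](C(C)C)(C(C)C)C(C)C)c4c3OC(C)(C)CC4)OC[C@H]21
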